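Side product is the steady figure of the summer run: from 3.00 min to 5.00 min it reads 66.6 %, 66.1 %, 66.7 %, level within the scatter of 1 percentage point. Target, though, slips from 31.2 % at 2.00 min to 26.2 % at 5.00 min, and that slip is what I would carry to the new flask for your quick number.

- summer: starting material 0.38 M; protic impurity 5 mM; run made earlier
- flask: starting material 0.25 M; protic impurity 5.00 mM; time 25 min

- summer (time / min: side product / %, target / %): 0.667: 49.9, 23.7; 1.33: 61.6, 28.8; 2.00: 65.1, 31.2; 3.00: 66.6, 28.2; 4.00: 66.1, 28.0; 5.00: 66.7, 26.2

(standard deviation of a reading: 1 percentage point)

- what was read earlier has a scatter of 1 percentage point, one standard deviation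

- share of side product in side product plus target at 1.2 s
- share of side product in side product plus target at 25 min
- which of side product and target there is more of at 25 min

I would count half-lives. Taking that slip as first-order, its rate constant k, the logarithm of the two target readings' ratio over the time between them, is 0.0582 min⁻¹. The target's half-life τ = ln(2)/k is then 11.9 min, a rough reading given the scatter. I carry the summer percentages to the new flask, whose protic impurity stands at the same 5.00 mM. From 2.00 min to 25 min is 1.93 half-lives, which leaves target near 8.18 %. With side product at 66.7 %, more than target, my share is 89.1 %. The time 1.2 s is earlier than any reading, so I commit to no share there.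

The forecast gives 68 % at 1.2 s, from 65 % to 71 %, and 85 % at 25 min, from 73 % to 96 %, with side product ahead, and it warns that “the endpoint is poorly constrained”. My share stands above its number but inside its range.

The flask gives 32.2 % at 1.2 s and 86.2 % at 25 min, with side product ahead, 66.4 % against 10.7 %. Side product draws level with target at 0.0539 min, later than 1.2 s.

    starting material → intermediate (k = 0.0233 s⁻¹)
    intermediate → side product (k = 0.442 s⁻¹)
    starting material → target (k = 0.0111 s⁻¹)
    target → over-reaction product (k = 7.39 × 10⁻⁴ s⁻¹)
    starting material + protic impurity → quenched substrate (k = 4.90 M⁻¹ s⁻¹)

Put τ on this flask: from 18.6 % of target at 12.5 min, 1.05 half-lives give 8.99 %, and the flask holds 10.7 %. For the neighbour flask with 0.0030 M of protic impurity, the count from summer gives 8.18 %, and that flask holds 10.8 %.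

The readings were computed with made-up constants.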